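## The problem

Target 25 is a 2,2-dimethyl-2H-chromene whose benzo ring (ring A) is fused to the pyran through C4a and C8a and carries a 2-(4-hydroxyphenyl)ethyl chain on C5 and a prenyl ether on C7; ring B is a free para-phenol at the far end of the C-alpha–C-beta bridge. Ring A is therefore a 1,2,3,5-tetrasubstituted resorcinol whose two oxygens must be told apart (O1 inside the pyran, O7 as an allylic ether), and C4a, flanked by C8a–O and the C5 chain, must receive the carbon that becomes C4. Direct C-prenylation of a 5-alkylresorcinol cannot do this cleanly, since the carbon between the two oxygens (C8) competes with C4a and the oxygens would still be identical. The target has no stereocenter and no double bond whose geometry must be set, so nothing can or need be relayed; the only sp3 stereocenters met on the way are racemic and are erased on aromatisation. The fragile parts are the C3=C4 alkene of the chromene and the aryl prenyl ether (both acid-labile; the ether is also cleaved by quinone oxidants and rearranges on strong heating), the other alkenes, which forbid hydrogenation, and the electron-rich phenols. The ring B oxygen must stay masked to the end by a group that leaves without acid, hydrogen or fluoride. The feature that invites a benzannulation is that the six carbons of ring A map one-to-one onto a vinylketene and an ynol ether: C8a is the ketene carbon, C8 and C7 are the alkyne carbons with oxygen already on C7, and C6, C5 and C4a are the remaining carbons of a cyclobutenone that already carries the chain and the prenyl group. C8 and C6 bear hydrogen, so a terminal ynol ether and a cyclobutenone unsubstituted at C2 are required.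

## Retrosynthesis

**25 to 24.** The last cut is the O–allyl bond on ring B. Ring B has to pass an organomagnesium step, aqueous acid, heating to about 110 °C, a quinone oxidation and fluoride, which rules out esters, acetals, electron-rich benzyl ethers and silyl ethers in turn. An allyl ether tolerates all of these and is removed under neutral conditions by zerovalent palladium. The forward step must ionise the unsubstituted allyl ether of 24 and spare the prenyl ether on O7; the weaker binding of a trisubstituted alkene to palladium is relied on for that.

**24 to 21 and 22.** The O7–CH2 bond of the prenyl ether is cut next, giving silyl ether 21 and prenyl bromide 22. The prenyl group cannot come earlier: a prenyl ynol ether would rearrange sigmatropically, and an aryl prenyl ether would not survive the quinone oxidation that closes the pyran. The cut removes five carbons and the most acid-sensitive ether. Forward, fluoride must free phenoxide 23 and the bromide must alkylate it on oxygen in the same flask.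

**21 to 19.** Opening the pyran at O1–C2 and restoring two hydrogens gives ortho-prenylphenol 19. A propargyl ether rearrangement or a condensation of a resorcinol with an enal would each have to choose between C4a and C8. Here there is no choice, because the five-carbon chain already sits on C4a and only the C8a hydroxyl is free. The forward reaction is an oxidative cyclisation through quinone methide 20 that must leave the C-alpha–C-beta bridge and the silyl ether untouched.

**19 to 10 and 14.** This is the strategic cut: C8–C8a, C6–C7 and C4a–C8a are broken together, dividing ring A into cyclobutenone 10 and silyl ynol ether 14. The cut turns a tetrasubstituted arene with differentiated oxygens into two small, non-aromatic pieces. The forward reaction must open 10 to vinylketene 15, add 14 in one orientation to give 16, reopen to 17 and electrocyclise through 18. A silyl ynol ether is preferred to an alkyl one because the resulting aryl silyl ether is the only C7–O group that can later be exchanged for prenyl without acid or forcing nucleophiles.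

**14 to 11.** The ynol ether is cut at O–Si and at C–O, back to ethyne 11 through acetylide 12 and ynolate 13. The forward sequence is oxidation of the acetylide at carbon followed by silylation on oxygen with a bulky silyl group; it is short, but 14 is the least documented compound of the plan.

**10 to 5 and 7.** The bond between the cyclobutenone C3 and the chain (C5–C-alpha of the target) is cut, giving vinylogous ester 5 and bromide 7, joined through organomagnesium 8 and carbinol 9. Alkylating a pre-formed 3-substituted cyclobutenone at C4 is not an option, because its enolate would be an antiaromatic cyclobutadienolate. Addition to 5 followed by acid transposition is reliable, and since C4 is flanked by both C1 and C3, direct addition–elimination and 1,2-addition–transposition give the same constitution.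

**5 to 2 and 3, and 2 to 1.** Cyclobutenone 5 is cut across C1–C2 and C3–C4 into prenylketene 4 and ethoxyethyne 3; the ketene comes from acid chloride 2 and acid 1. Enolate prenylation of 3-ethoxycyclobutenone is set aside for the antiaromaticity reason above. The cycloaddition places the prenyl group on C4 by construction.

**7 to 6.** The allyl ether of 7 is cut to 4-(2-bromoethyl)phenol 6; the forward step is an O-alkylation that must outrun self-alkylation at the primary bromide.

## Roads not taken

**Alternative 1:** Here C5–C-alpha and C4a–C4 are cut and ring A is bought intact. 1-Iodo-2,4-bis(methoxymethoxy)benzene A1, 4-(2-bromoethyl)phenyl 2,2-dimethylpropanoate A2 (the pivalate of 6) and 2-methylbut-3-en-2-ol A3 would be merged in a Catellani reaction (Pd(OAc)2, tri(2-furyl)phosphine, norbornene, Cs2CO3). The free ortho C–H of A1 is alkylated by A2 through a norbornene-derived palladacycle, and the ipso carbon is then closed off by Heck coupling with A3. The product is 4-[2-[2-[(E)-3-hydroxy-3-methylbut-1-enyl]-3,5-bis(methoxymethoxy)phenyl]ethyl]phenyl 2,2-dimethylpropanoate A4; no ring closes.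

- Merits: three commercial or one-step components, one catalytic step for both carbon–carbon bonds, and an overall count of about six or seven steps, shorter than the chosen plan. None of its reagents is as delicate as ynol ether 14.
- Weak points: A2 is a 2-arylethyl bromide and can lose HBr under carbonate at the reaction temperature, giving a styrene that is itself a Heck acceptor. The two ring A oxygens emerge identically protected, and the acetals must be removed with acid in the presence of a tertiary allylic alcohol on a very electron-rich ring. The E alkene must isomerise (through the allyl cation) before O1–C2 can close, under conditions that invite Friedel–Crafts oligomerisation.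
- Comparison: this road is better in step economy and reagent robustness. The chosen plan offers oxygens differentiated by mechanism, the C4a substituent delivered as the prenyl group itself, and no acid once prenyl-derived units are present.

**Alternative 2:** Here C5–C6 and C4a–C8a are cut together with O1–C2. 1-Methoxy-1,3-bis(trimethylsilyloxy)buta-1,3-diene A5 (geometric mixture at C1) would add across the triple bond of 8-[4-(tert-butyldimethylsilyloxy)phenyl]-2-methyloct-2-en-5-yn-4-one A6. Acid work-up aromatises ring A, and the new C8a phenol adds to the enone to give 5-[2-[4-(tert-butyldimethylsilyloxy)phenyl]ethyl]-7-hydroxy-2,2-dimethylchroman-4-one A7.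

- Merits: both rings form in one operation, O1 is locked in the ring while the C7 hydroxyl is free for prenylation, and the reagents are robust.
- Weak points: A6 has two electrophilic unsaturated termini, so the site and orientation of the diene addition must be controlled. A6 itself needs several steps. C4 arrives as a ketone, so reduction and dehydration are still required, and the dehydration uses acid on a molecule that by then should carry the prenyl ether.
- Comparison: length is about the same, and reagent reliability favours this road. The chosen plan avoids the oxidation-state detour at C4 and completes the pyran by one oxidative step.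

**Alternative 3:** Here only C4a–C5 is cut, in the manner of polyketide folding. 6-[2,4-Dioxo-6-[4-(triisopropylsilyloxy)phenyl]hexyl]-2,2-dimethyl-4H-1,3-dioxin-4-one A8 would undergo base-mediated aldol addition of its vinylogous ester carbon to the terminal ketone and acid-promoted dehydration. This gives 7-hydroxy-2,2-dimethyl-5-[2-[4-(triisopropylsilyloxy)phenyl]ethyl]-4H-1,3-benzodioxin-4-one A9.

- Merits: very mild aromatisation, unambiguous regiochemistry, and a free C7 hydroxyl next to a masked C8a oxygen.
- Weak points: C4 emerges at the carboxyl oxidation level and C2, C3 and the two methyls are absent. The dioxinone must be reduced or opened, three carbons added and the chromene unsaturation created, all in the presence of the prenyl ether or before it with extra protection. A8 is itself a multi-step, cyclisation-prone intermediate.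
- Comparison: it is the safest road for making ring A but clearly the longest overall. The chosen plan carries all pyran carbons into the ring-forming step, at the cost of the sensitive ynol ether.

Key step: step 6

Assumption: 5-methylhex-4-enoic acid 1 is treated as a purchasable acid and ethyne 11 as cylinder gas; every sp3 stereocenter on the way (in 5, 9, 10, 16 and 18) is racemic and is erased before the target.

## Route

Step 1
Reactants: 1 5-methylhex-4-enoic acid
Product: 2 5-methylhex-4-enoyl chloride
Conditions: (COCl)2, DMF (cat.), CH2Cl2, 0 °C to rt; volatiles removed under vacuum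
Reagents that add atoms: oxalyl chloride, O=C(Cl)C(=O)Cl
Why: Acyl chloride formation under chloroiminium catalysis; the remote trisubstituted alkene should survive the brief contact with HCl, and thorough removal of volatiles keeps acid away from the alkynyl ether of the next step.

Step 2
Reactants: 2 5-methylhex-4-enoyl chloride; 3 ethoxyethyne
Product: 5 racemic 3-ethoxy-4-(3-methylbut-2-enyl)cyclobut-2-en-1-one, via prenylketene 4 (not isolated)
Conditions: Et3N (slow addition), 3 (2 equiv), Et2O, 0 °C to rt
Reagents that add atoms: none
Why: Dehydrochlorination gives the aldoketene, which the alkoxyalkyne captures in a regiospecific ketene–alkyne [2+2] cycloaddition (terminal alkyne carbon to the ketene carbonyl carbon), the classical entry to 4-substituted 3-alkoxycyclobutenones. Slow base addition and excess alkyne hold back ketene dimerisation, the one-carbon tether keeps the ketene away from its own alkene, and C4 forms racemic.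

Step 3
Reactants: 6 4-(2-bromoethyl)phenol
Product: 7 1-(2-bromoethyl)-4-(prop-2-enyloxy)benzene
Conditions: allyl bromide (1.5 equiv), K2CO3, acetone, rt to 50 °C
Reagents that add atoms: 3-bromoprop-1-ene (allyl bromide), C=CCBr
Why: Williamson ether synthesis; the allylic bromide is far more reactive than the primary alkyl bromide of the substrate, so the phenoxide should be consumed before self-alkylation or loss of HBr matters.

Step 4
Reactants: 7 1-(2-bromoethyl)-4-(prop-2-enyloxy)benzene; 5 racemic 3-ethoxy-4-(3-methylbut-2-enyl)cyclobut-2-en-1-one
Product: 10 racemic 4-(3-methylbut-2-enyl)-3-[2-[4-(prop-2-enyloxy)phenyl]ethyl]cyclobut-2-en-1-one, via arylethylmagnesium bromide 8 (not isolated), via cyclobutenol adduct 9 (not isolated)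
Conditions: Mg, I2 (cat.), THF, rt to 40 °C; then 5, THF, −78 °C; then 1 M aq. HCl, −78 to 0 °C
Reagents that add atoms: water, O
Why: Grignard 1,2-addition to the vinylogous ester followed by acid-promoted hydrolysis with allylic transposition (Stork–Danheiser-type sequence). The cyclobutenone cannot enolise without becoming antiaromatic, so deprotonation does not compete. Because C4 is bonded to both C1 and C3, conjugate addition–elimination would give the same constitution; C4 stays racemic.

Step 5
Reactants: 11 ethyne
Product: 14 (ethynyloxy)tri(propan-2-yl)silane, via lithium acetylide 12 (not isolated), via lithium ethynolate 13 (not isolated)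
Conditions: n-BuLi, THF, −78 °C (excess ethyne); LiOOt-Bu (from t-BuOOH and LiN(SiMe3)2, THF, −78 °C), −78 to −20 °C; TIPSOTf, −78 to 0 °C; pentane, cold aq. NaHCO3, Et3N-deactivated SiO2, stored cold
Reagents that add atoms: tert-butyl hydroperoxide, CC(C)(C)OO; triisopropylsilyl trifluoromethanesulfonate, CC(C)[Si](OS(=O)(=O)C(F)(F)F)(C(C)C)C(C)C
Why: Electrophilic oxygen transfer from the lithium peroxide to the acetylide carbon gives the ynolate, the established route from terminal alkynes to silyl ynol ethers. The hard, bulky silyl triflate should silylate on oxygen, and the triisopropylsilyl group is chosen because it best resists the later shift of silicon from oxygen to carbon.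

Step 6
Reactants: 10 racemic 4-(3-methylbut-2-enyl)-3-[2-[4-(prop-2-enyloxy)phenyl]ethyl]cyclobut-2-en-1-one; 14 (ethynyloxy)tri(propan-2-yl)silane
Product: 19 2-(3-methylbut-2-enyl)-3-[2-[4-(prop-2-enyloxy)phenyl]ethyl]-5-(triisopropylsilyloxy)phenol, via vinylketene 15 (not isolated), via dienylcyclobutenone 16 (not isolated), via dienylketene 17 (not isolated), via cyclohexadienone 18 (not isolated)
Conditions: 14 (2 equiv), toluene (degassed), 80 °C then 110 °C, sealed tube, argon
Reagents that add atoms: none
Why: Thermal conrotatory four-electron opening of 10 releases ring strain and gives vinylketene 15, the C4 prenyl group rotating outward so that it ends up remote from the ketene. Ynol ether 14 then adds across the ketene C=C bond in a [2+2] cycloaddition, its nucleophilic terminal carbon (future C8) bonding to the ketene carbon (future C8a) and its oxygen-bearing carbon (future C7) to the ketene alpha carbon (future C6), which gives cyclobutenone 16. A second four-electron opening of 16 gives dienylketene 17, whose six-electron disrotatory electrocyclisation re-forms C4a–C8a and closes the six-membered carbocycle ring A as dienone 18, and tautomerisation delivers phenol 19. The closest known reaction is the Danheiser benzannulation of cyclobutenones with C-alkyl triisopropylsilyl ynol ethers to resorcinol monosilyl ethers; 14 is the unsubstituted member of that class. No stereocenter is created that persists, since C4 of 10 and C6 of 18 are racemic sp3 carbons that become aromatic. Regiochemistry rests on the polarisation of the ynol ether, so the free hydroxyl appears on C8a, the silyl ether on C7 and the two carbon substituents on C4a and C5 with no isomer possible. Chemoselectivity rests on the much higher ketenophilicity of the ynol ether compared with the prenyl and allyl alkenes, supported by the outward rotation that prevents internal capture and by the excess of 14, which also limits acylation of 19 by 15. The temperature is kept as low as the opening of 10 allows so that migration of silicon from oxygen to carbon in 14 does not outrun its capture.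

Step 7
Reactants: 19 2-(3-methylbut-2-enyl)-3-[2-[4-(prop-2-enyloxy)phenyl]ethyl]-5-(triisopropylsilyloxy)phenol
Product: 21 2,2-dimethyl-5-[2-[4-(prop-2-enyloxy)phenyl]ethyl]-7-(triisopropylsilyloxy)-2H-chromene, via quinone methide 20 (not isolated)
Conditions: DDQ (1.1 equiv), benzene, rt to 80 °C
Reagents that add atoms: none
Why: DDQ cyclodehydrogenation of an ortho-prenylphenol: hydride loss from the benzylic CH2, assisted by the ortho hydroxyl and the para silyloxy group, gives the ortho-quinone methide, which closes O1–C2 by six-electron oxa-electrocyclisation. The C-alpha–C-beta bridge has no comparable activation and should not be dehydrogenated under these conditions.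

Step 8
Reactants: 21 2,2-dimethyl-5-[2-[4-(prop-2-enyloxy)phenyl]ethyl]-7-(triisopropylsilyloxy)-2H-chromene; 22 1-bromo-3-methylbut-2-ene
Product: 24 2,2-dimethyl-7-(3-methylbut-2-enyloxy)-5-[2-[4-(prop-2-enyloxy)phenyl]ethyl]-2H-chromene, via cesium phenoxide 23 (not isolated)
Conditions: CsF, DMF, rt; then 22, 0 °C to rt
Reagents that add atoms: none
Why: Fluoride cleaves the aryl silyl ether to the cesium phenoxide, which is alkylated in the same flask by the allylic bromide (desilylative Williamson etherification). The cesium counter-ion in a dipolar aprotic solvent favours O- over C-alkylation, and the chromene and allyl ether are inert to fluoride.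

Step 9
Reactants: 24 2,2-dimethyl-7-(3-methylbut-2-enyloxy)-5-[2-[4-(prop-2-enyloxy)phenyl]ethyl]-2H-chromene
Product: 25 4-[2-[2,2-dimethyl-7-(3-methylbut-2-enyloxy)-2H-chromen-5-yl]ethyl]phenol
Conditions: Pd(PPh3)4 (cat.), morpholine, THF, rt
Reagents that add atoms: none
Why: Tsuji–Trost deallylation: zerovalent palladium ionises the unsubstituted allyl aryl ether to a π-allyl complex that morpholine intercepts. The prenyl ether, whose trisubstituted alkene coordinates palladium poorly, and the chromene should be left alone under these neutral conditions.

## Compound list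

1 | 5-methylhex-4-enoic acid | CC(C)=CCCC(=O)O | starting material
2 | 5-methylhex-4-enoyl chloride | CC(C)=CCCC(=O)Cl | intermediate
3 | ethoxyethyne | C#COCC | starting material
4 | 5-methylhexa-1,4-dien-1-one (prenylketene) | CC(C)=CCC=C=O | intermediate (not isolated)
5 | racemic 3-ethoxy-4-(3-methylbut-2-enyl)cyclobut-2-en-1-one | CCOC1=CC(=O)C1CC=C(C)C | intermediate
6 | 4-(2-bromoethyl)phenol | Oc1ccc(CCBr)cc1 | starting material
7 | 1-(2-bromoethyl)-4-(prop-2-enyloxy)benzene | C=CCOc1ccc(CCBr)cc1 | intermediate
8 | bromo[2-[4-(prop-2-enyloxy)phenyl]ethyl]magnesium | C=CCOc1ccc(CC[Mg]Br)cc1 | intermediate (not isolated)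
9 | 3-ethoxy-4-(3-methylbut-2-enyl)-1-[2-[4-(prop-2-enyloxy)phenyl]ethyl]cyclobut-2-en-1-ol (racemic, both diastereomers) | CCOC1=CC(O)(CCc2ccc(OCC=C)cc2)C1CC=C(C)C | intermediate (not isolated)
10 | racemic 4-(3-methylbut-2-enyl)-3-[2-[4-(prop-2-enyloxy)phenyl]ethyl]cyclobut-2-en-1-one | O=C1C=C(CCc2ccc(OCC=C)cc2)C1CC=C(C)C | intermediate
11 | ethyne | C#C | starting material
12 | lithium acetylide | [Li+].[C-]#C | intermediate (not isolated)
13 | lithium ethynolate | [Li+].[O-]C#C | intermediate (not isolated)
14 | (ethynyloxy)tri(propan-2-yl)silane | C#CO[Si](C(C)C)(C(C)C)C(C)C | intermediate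
15 | (3E)-7-methyl-3-[2-[4-(prop-2-enyloxy)phenyl]ethyl]octa-1,3,6-trien-1-one | O=C=C/C(CCc1ccc(OCC=C)cc1)=C/CC=C(C)C | intermediate (not isolated)
16 | racemic 4-[(3E)-7-methyl-1-[4-(prop-2-enyloxy)phenyl]octa-3,6-dien-3-yl]-3-(triisopropylsilyloxy)cyclobut-2-en-1-one | O=C1C=C(O[Si](C(C)C)(C(C)C)C(C)C)C1/C(CCc2ccc(OCC=C)cc2)=C/CC=C(C)C | intermediate (not isolated)
17 | (3E,5E)-9-methyl-5-[2-[4-(prop-2-enyloxy)phenyl]ethyl]-3-(triisopropylsilyloxy)deca-1,3,5,8-tetraen-1-one | O=C=C/C(O[Si](C(C)C)(C(C)C)C(C)C)=C\C(CCc1ccc(OCC=C)cc1)=C\CC=C(C)C | intermediate (not isolated)
18 | racemic 6-(3-methylbut-2-enyl)-5-[2-[4-(prop-2-enyloxy)phenyl]ethyl]-3-(triisopropylsilyloxy)cyclohexa-2,4-dien-1-one | O=C1C=C(O[Si](C(C)C)(C(C)C)C(C)C)C=C(CCc2ccc(OCC=C)cc2)C1CC=C(C)C | intermediate (not isolated)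
19 | 2-(3-methylbut-2-enyl)-3-[2-[4-(prop-2-enyloxy)phenyl]ethyl]-5-(triisopropylsilyloxy)phenol | CC(C)=CCc1c(O)cc(O[Si](C(C)C)(C(C)C)C(C)C)cc1CCc1ccc(OCC=C)cc1 | intermediate
20 | (6Z)-6-(3-methylbut-2-enylidene)-5-[2-[4-(prop-2-enyloxy)phenyl]ethyl]-3-(triisopropylsilyloxy)cyclohexa-2,4-dien-1-one | O=C1C=C(O[Si](C(C)C)(C(C)C)C(C)C)C=C(CCc2ccc(OCC=C)cc2)/C1=C/C=C(C)C | intermediate (not isolated)
21 | 2,2-dimethyl-5-[2-[4-(prop-2-enyloxy)phenyl]ethyl]-7-(triisopropylsilyloxy)-2H-chromene | CC1(C)C=Cc2c(CCc3ccc(OCC=C)cc3)cc(O[Si](C(C)C)(C(C)C)C(C)C)cc2O1 | intermediate
22 | 1-bromo-3-methylbut-2-ene | CC(C)=CCBr | starting material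
23 | cesium 2,2-dimethyl-5-[2-[4-(prop-2-enyloxy)phenyl]ethyl]-2H-chromen-7-olate | [Cs+].[O-]c1cc(CCc2ccc(OCC=C)cc2)c2C=CC(C)(C)Oc2c1 | intermediate (not isolated)
24 | 2,2-dimethyl-7-(3-methylbut-2-enyloxy)-5-[2-[4-(prop-2-enyloxy)phenyl]ethyl]-2H-chromene | CC(C)=CCOc1cc(CCc2ccc(OCC=C)cc2)c2c(c1)OC(C)(C)C=C2 | intermediate
25 | 4-[2-[2,2-dimethyl-7-(3-methylbut-2-enyloxy)-2H-chromen-5-yl]ethyl]phenol | CC(C)=CCOc1cc(CCc2ccc(O)cc2)c2c(c1)OC(C)(C)C=C2 | target

## Step count and least certain steps

Total: 9 steps. Longest linear sequence: 7 steps (steps 1, 2, 4, 6, 7, 8, 9).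

**Step 6 (key step).** The most likely failure is loss of the ketenophile: silicon can migrate from oxygen to the unhindered terminal carbon of 14 at the temperature needed to open 10, giving an unreactive silylketene before the vinylketene appears. Two lesser risks are capture of the minor inward-rotated vinylketene by its own prenyl alkene and acylation of the product phenol by 15.

The fallback separates ketene generation from heat. It sets out from 10 and 14: 10 is opened photochemically at room temperature (about 350 nm, Pyrex) in the presence of 14, so that the [2+2] capture takes place cold and the cascade stops at cyclobutenone 16. Compound 16 is then aromatised on its own by heating in toluene, and the route is rejoined at 19. No compound outside the list is made. If 14 itself proves unusable, the fallback under step 5 applies.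

**Step 5.** The ynolate may never form cleanly, because lithium acetylide 12 disproportionates to the insoluble dilithium salt on warming. If it does form, silylation may occur on carbon rather than oxygen, or the product may hydrolyse during isolation.

The fallback gives up the silyl ynol ether for an alkyl ynol ether whose alkyl group is still fluoride-labile, and sets out from 10.
- 2-(Trimethylsilyl)ethanol is added as its potassium alkoxide (KH, THF) to trichloroethylene to give [2-[(E)-1,2-dichloroethenyl]oxyethyl]trimethylsilane F1.
- n-BuLi (two equivalents, −78 °C) followed by a proton quench converts it into [2-(ethynyloxy)ethyl]trimethylsilane F2.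
- Benzannulation of 10 with F2 at 80 °C, alkoxyacetylenes being the original ketenophiles of this reaction, should give 2-(3-methylbut-2-enyl)-3-[2-[4-(prop-2-enyloxy)phenyl]ethyl]-5-[2-(trimethylsilyl)ethoxy]phenol F3.
- DDQ as in step 7 gives 2,2-dimethyl-5-[2-[4-(prop-2-enyloxy)phenyl]ethyl]-7-[2-(trimethylsilyl)ethoxy]-2H-chromene F4.
- CsF in DMF at 80 to 100 °C induces beta-elimination to phenoxide 23, which is prenylated with 22, rejoining the route at 24.

**Step 7.** The oxidant may attack elsewhere: dehydrogenation of the C-alpha–C-beta bridge to a stilbene, or oxidation next to the electron-rich ring B, could compete with formation of the quinone methide, and the acidic hydroquinone by-product could loosen the silyl ether.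

The fallback replaces hydride abstraction by selenium chemistry and sets out from 19. PhSeCl (CH2Cl2, −78 °C) induces 6-endo selenoetherification at the tertiary carbon of the prenyl group, giving racemic 2,2-dimethyl-3-(phenylselanyl)-5-[2-[4-(prop-2-enyloxy)phenyl]ethyl]-7-(triisopropylsilyloxy)chromane F5. Oxidation at selenium with H2O2 and pyridine, followed by syn-elimination towards C4, rejoins the route at 21.

**Step 9.** Chemoselectivity may be lost if palladium also ionises the prenyl ether on O7, removing it or scrambling it to the reverse-prenyl isomer.

The fallback reorders the protecting groups so that no prenyl ether is present when palladium is used, and sets out from 21.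
- Pd(PPh3)4 and morpholine remove the allyl group first, giving 4-[2-[2,2-dimethyl-7-(triisopropylsilyloxy)-2H-chromen-5-yl]ethyl]phenol F6.
- Pivaloyl chloride, Et3N and DMAP give 4-[2-[2,2-dimethyl-7-(triisopropylsilyloxy)-2H-chromen-5-yl]ethyl]phenyl 2,2-dimethylpropanoate F7.
- Fluoride-triggered prenylation with 22 as in step 8 gives 4-[2-[2,2-dimethyl-7-(3-methylbut-2-enyloxy)-2H-chromen-5-yl]ethyl]phenyl 2,2-dimethylpropanoate F8.
- NaOMe in MeOH removes the ester and rejoins the route at 25.

## Further compounds

F0 | step 6 | none | none
F1 | step 5 | [2-[(E)-1,2-dichloroethenyl]oxyethyl]trimethylsilane | Cl/C=C(/Cl)OCC[Si](C)(C)C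
F2 | step 5 | [2-(ethynyloxy)ethyl]trimethylsilane | C#COCC[Si](C)(C)C
F3 | step 5 | 2-(3-methylbut-2-enyl)-3-[2-[4-(prop-2-enyloxy)phenyl]ethyl]-5-[2-(trimethylsilyl)ethoxy]phenol | CC(C)=CCc1c(O)cc(OCC[Si](C)(C)C)cc1CCc1ccc(OCC=C)cc1
F4 | step 5 | 2,2-dimethyl-5-[2-[4-(prop-2-enyloxy)phenyl]ethyl]-7-[2-(trimethylsilyl)ethoxy]-2H-chromene | CC1(C)C=Cc2c(CCc3ccc(OCC=C)cc3)cc(OCC[Si](C)(C)C)cc2O1
F5 | step 7 | racemic 2,2-dimethyl-3-(phenylselanyl)-5-[2-[4-(prop-2-enyloxy)phenyl]ethyl]-7-(triisopropylsilyloxy)chromane | CC1(C)Oc2cc(O[Si](C(C)C)(C(C)C)C(C)C)cc(CCc3ccc(OCC=C)cc3)c2CC1[Se]c1ccccc1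
F6 | step 9 | 4-[2-[2,2-dimethyl-7-(triisopropylsilyloxy)-2H-chromen-5-yl]ethyl]phenol | CC1(C)C=Cc2c(CCc3ccc(O)cc3)cc(O[Si](C(C)C)(C(C)C)C(C)C)cc2O1
F7 | step 9 | 4-[2-[2,2-dimethyl-7-(triisopropylsilyloxy)-2H-chromen-5-yl]ethyl]phenyl 2,2-dimethylpropanoate | CC1(C)C=Cc2c(CCc3ccc(OC(=O)C(C)(C)C)cc3)cc(O[Si](C(C)C)(C(C)C)C(C)C)cc2O1
F8 | step 9 | 4-[2-[2,2-dimethyl-7-(3-methylbut-2-enyloxy)-2H-chromen-5-yl]ethyl]phenyl 2,2-dimethylpropanoate | CC(C)=CCOc1cc(CCc2ccc(OC(=O)C(C)(C)C)cc2)c2c(c1)OC(C)(C)C=C2
A1 | alternative 1 | 1-iodo-2,4-bis(methoxymethoxy)benzene | COCOc1ccc(I)c(OCOC)c1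
A2 | alternative 1 | 4-(2-bromoethyl)phenyl 2,2-dimethylpropanoate | CC(C)(C)C(=O)Oc1ccc(CCBr)cc1
A3 | alternative 1 | 2-methylbut-3-en-2-ol | CC(C)(O)C=C
A4 | alternative 1 | 4-[2-[2-[(E)-3-hydroxy-3-methylbut-1-enyl]-3,5-bis(methoxymethoxy)phenyl]ethyl]phenyl 2,2-dimethylpropanoate | CC(C)(O)/C=C/c1c(OCOC)cc(OCOC)cc1CCc1ccc(OC(=O)C(C)(C)C)cc1
A5 | alternative 2 | 1-methoxy-1,3-bis(trimethylsilyloxy)buta-1,3-diene (geometric mixture at C1) | COC(O[Si](C)(C)C)=CC(=C)O[Si](C)(C)C
A6 | alternative 2 | 8-[4-(tert-butyldimethylsilyloxy)phenyl]-2-methyloct-2-en-5-yn-4-one | CC(C)=CC(=O)C#CCCc1ccc(O[Si](C)(C)C(C)(C)C)cc1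
A7 | alternative 2 | 5-[2-[4-(tert-butyldimethylsilyloxy)phenyl]ethyl]-7-hydroxy-2,2-dimethylchroman-4-one | CC1(C)CC(=O)c2c(CCc3ccc(O[Si](C)(C)C(C)(C)C)cc3)cc(O)cc2O1
A8 | alternative 3 | 6-[2,4-dioxo-6-[4-(triisopropylsilyloxy)phenyl]hexyl]-2,2-dimethyl-4H-1,3-dioxin-4-one | CC1(C)OC(CC(=O)CC(=O)CCc2ccc(O[Si](C(C)C)(C(C)C)C(C)C)cc2)=CC(=O)O1
A9 | alternative 3 | 7-hydroxy-2,2-dimethyl-5-[2-[4-(triisopropylsilyloxy)phenyl]ethyl]-4H-1,3-benzodioxin-4-one | CC1(C)Oc2cc(O)cc(CCc3ccc(O[Si](C(C)C)(C(C)C)C(C)C)cc3)c2C(=O)O1
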